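**Strategy**

Everything rests on disconnecting ring C at the O1–C8a bond. Because O1 joins the stereogenic carbon C2 to the aromatic carbon C8a of ring A, the pyran ring can be closed from the aryl side while the C2–O bond, and with it the C2 configuration, stays untouched. One palladium-catalysed intramolecular aryl etherification turns the open-chain bromo diol into the 2,4-cis flavan-4-ol. The precursor is an anti-1,3-diol: its (S)-carbinol at C2 comes from a catalytic asymmetric Mukaiyama aldol between an A-ring enol silane and the geranylated B-ring aldehyde, and C4 is held as an alcohol until the ring is closed, then oxidised.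

Key step: step 10

**Assumptions and remarks on the chemistry**

- Geranyl means (2E)-3,7-dimethylocta-2,6-dien-1-yl throughout.
- Assumption: the antipode of the aldol catalyst in step 8 is the one that gives Si-face addition to the aldehyde. It would be assigned on the first run by Mosher ester analysis of the aldol; both antipodes are accessible from the enantiomeric binaphthyldiamines.
- Stereochemical bookkeeping: the structures are self-consistent and none needed correcting. The (1S,3S)-diol is the anti isomer and cyclises to the (2S,4S)-flavan-4-ol, which is the 2,4-cis isomer. The C4 centre is erased by the later oxidation, so only C2 has to be enantiopure.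
- The C4 hydroxyl is left free in the cyclisation precursor. Silylation would favour the less hindered C2 hydroxyl, so masking C4 alone would cost at least three steps, and a free C4–OH cannot close a ring on C8a (see step 10).

**Route**

Step 1
Reactants: 1 5-bromoresorcinol
Product: 2 1-(2-bromo-4,6-dihydroxyphenyl)ethan-1-one
Conditions: AcOH, BF3·OEt2 (Lewis acid medium), 90 °C; aqueous work-up
Reagents that add atoms: acetic acid, CC(=O)O
Why: Friedel–Crafts (Nencki-type) C-acylation, in which the activated acetic acid should attack the ring position para to one hydroxyl and ortho to the other (next to bromine), the usual site for 5-substituted resorcinols, while the position between the two hydroxyls is disfavoured; no stereocentre is formed.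

Step 2
Reactants: 2 1-(2-bromo-4,6-dihydroxyphenyl)ethan-1-one
Product: 3 1-[2-bromo-4,6-bis(methoxymethoxy)phenyl]ethan-1-one
Conditions: NaH (2.4 equiv), MOMCl (2.5 equiv), DMF, 0 °C → rt
Reagents that add atoms: chloromethyl methyl ether (MOMCl), COCCl
Why: Williamson-type O-alkylation, in which NaH forms both phenoxides irreversibly, including the hydrogen-bonded one next to the ketone, and MOMCl traps them as base-stable acetals that should survive every step up to the final acid treatment.

Step 3
Reactants: 3 1-[2-bromo-4,6-bis(methoxymethoxy)phenyl]ethan-1-one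
Product: 4 {1-[2-bromo-4,6-bis(methoxymethoxy)phenyl]ethenyl}oxy(trimethyl)silane
Conditions: LiHMDS, THF, −78 °C; TMSCl, −78 → 0 °C; non-aqueous work-up, used crude
Reagents that add atoms: chlorotrimethylsilane, C[Si](C)(C)Cl
Why: Kinetic enolisation and O-silylation, in which the non-nucleophilic amide removes a proton from the only enolisable position (the acetyl methyl) without touching the aryl bromide or the MOM ethers, and TMSCl traps the enolate on oxygen.

Step 4
Reactants: 5 2-hydroxy-4-methoxybenzaldehyde
Product: 6 5-bromo-2-hydroxy-4-methoxybenzaldehyde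
Conditions: NBS, MeCN, 0 °C → rt
Reagents that add atoms: N-bromosuccinimide, O=C1CCC(=O)N1Br
Why: Electrophilic aromatic bromination, directed to C5 because it is para to the free hydroxyl, ortho to the methoxy group and meta to the formyl group, and less hindered than C3 between the two oxygens.

Step 5
Reactants: 6 5-bromo-2-hydroxy-4-methoxybenzaldehyde
Product: 7 5-bromo-4-methoxy-2-(methoxymethoxy)benzaldehyde
Conditions: MOMCl, i-Pr2NEt, CH2Cl2, 0 °C → rt
Reagents that add atoms: chloromethyl methyl ether (MOMCl), COCCl
Why: O-alkylation of the salicylaldehyde hydroxyl with MOMCl under amine base, a routine protection that gives the B ring the same acetal group as the A ring so that one final operation removes all three.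

Step 6
Reactants: 7 5-bromo-4-methoxy-2-(methoxymethoxy)benzaldehyde
Product: 8 4-methoxy-2-(methoxymethoxy)-5-(4,4,5,5-tetramethyl-1,3,2-dioxaborolan-2-yl)benzaldehyde
Conditions: B2pin2, Pd(dppf)Cl2 (3 mol%), KOAc, 1,4-dioxane, 90 °C
Reagents that add atoms: bis(pinacolato)diboron, CC1(C)OB(OC1(C)C)B1OC(C)(C)C(C)(C)O1
Why: Miyaura borylation, in which oxidative addition into the C–Br bond, acetate-assisted transmetalation and reductive elimination give the aryl boronate; the weak base should prevent onward biaryl coupling and the aldehyde is tolerated.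

Step 7
Reactants: 8 4-methoxy-2-(methoxymethoxy)-5-(4,4,5,5-tetramethyl-1,3,2-dioxaborolan-2-yl)benzaldehyde; 9 geranyl bromide
Product: 10 5-geranyl-4-methoxy-2-(methoxymethoxy)benzaldehyde
Conditions: Pd(PPh3)4 (5 mol%), K2CO3, THF/H2O, 60 °C
Reagents that add atoms: none
Why: Suzuki–Miyaura allyl–aryl coupling, in which geranyl bromide forms a π-allylpalladium complex and the aryl group is delivered to the less substituted allyl terminus, so the linear product with the E geometry of the 2,3-alkene retained is expected.

Step 8
Reactants: 4 {1-[2-bromo-4,6-bis(methoxymethoxy)phenyl]ethenyl}oxy(trimethyl)silane; 10 5-geranyl-4-methoxy-2-(methoxymethoxy)benzaldehyde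
Product: 12 (3S)-1-[2-bromo-4,6-bis(methoxymethoxy)phenyl]-3-[5-geranyl-4-methoxy-2-(methoxymethoxy)phenyl]-3-hydroxypropan-1-one, via trichlorosilyl aldolate 11 (not isolated)
Conditions: SiCl4 (1.2 equiv), chiral binaphthyldiamine-derived bisphosphoramide (5 mol%, antipode as in the assumption above), i-Pr2NEt (cat.), CH2Cl2, −78 °C; buffered aqueous work-up
Reagents that add atoms: none
Why: Lewis-base-activated SiCl4 Mukaiyama aldol, a reaction type established for TMS enol ethers of methyl ketones with aromatic aldehydes, in which the chiral chlorosilicon cation binds the aldehyde and shields one face so that the CH2 terminus of the enol silane adds through an open transition state to the Si face and the new carbinol (later C2) is S.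

Step 9
Reactants: 12 (3S)-1-[2-bromo-4,6-bis(methoxymethoxy)phenyl]-3-[5-geranyl-4-methoxy-2-(methoxymethoxy)phenyl]-3-hydroxypropan-1-one
Product: 14 (1S,3S)-1-[2-bromo-4,6-bis(methoxymethoxy)phenyl]-3-[5-geranyl-4-methoxy-2-(methoxymethoxy)phenyl]propane-1,3-diol, via cyclic diacetoxyborate 13 (not isolated)
Conditions: Me4NBH(OAc)3, MeCN/AcOH (little AcOH), −30 °C; aqueous Rochelle salt work-up
Reagents that add atoms: none
Why: Evans–Saksena reduction, in which the existing hydroxyl exchanges onto boron and hydride is delivered intramolecularly through a chair six-membered transition state, which should give the 1,3-anti diol with the new carbinol S, while the low temperature protects the acid-sensitive benzylic alcohols and MOM ethers.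

Step 10
Reactants: 14 (1S,3S)-1-[2-bromo-4,6-bis(methoxymethoxy)phenyl]-3-[5-geranyl-4-methoxy-2-(methoxymethoxy)phenyl]propane-1,3-diol
Product: 15 (2S,4S)-2-[5-geranyl-4-methoxy-2-(methoxymethoxy)phenyl]-5,7-bis(methoxymethoxy)-3,4-dihydro-2H-chromen-4-ol (2,4-cis)
Conditions: Pd(OAc)2 (5 mol%), 2-(di-tert-butylphosphino)-1,1'-binaphthyl (7 mol%), Cs2CO3, toluene, 70 °C
Reagents that add atoms: none
Why: Pd(0) inserts into the C8a–Br bond, carbonate-assisted exchange puts the C2 alkoxide on palladium (a seven-membered oxapalladacycle through C8a, C4a, C4, C3, C2 and O), and C(aryl)–O reductive elimination forms O1–C8a. The closest known reaction type is the Buchwald–Hartwig-type intramolecular etherification of aryl bromides with secondary alcohols, which gives 2-substituted chromans without loss of configuration at the carbinol carbon. Ring C closes in a six-membered exo sense, the oxygen attacking the aryl carbon while bromide leaves outside the ring. No stereocentre is made: neither the C2–O nor the C4–O bond is broken, so (1S,3S)-14 maps onto (2S,4S)-15, the 2,4-cis isomer with both substituents pseudo-equatorial. Site selectivity between the two hydroxyls follows from ring size, because the C4 alkoxide can only form a five-membered chelate whose reductive elimination would need a benzoxetene and whose C4–H cannot easily become syn-coplanar with Pd–O, so it should simply exchange back. The selectivity that must be won is reductive elimination over β-hydride elimination at C2–H, and the bulky, electron-rich di-tert-butyl biaryl phosphine is chosen to provide it by enforcing a low-coordinate palladium alkoxide.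

Step 11
Reactants: 15 (2S,4S)-2-[5-geranyl-4-methoxy-2-(methoxymethoxy)phenyl]-5,7-bis(methoxymethoxy)-3,4-dihydro-2H-chromen-4-ol
Product: 16 (2S)-2-[5-geranyl-4-methoxy-2-(methoxymethoxy)phenyl]-5,7-bis(methoxymethoxy)-2,3-dihydro-4H-chromen-4-one
Conditions: Dess–Martin periodinane, NaHCO3, CH2Cl2, 0 °C → rt
Reagents that add atoms: none
Why: Dess–Martin oxidation of the secondary benzylic alcohol to the aryl ketone under bicarbonate buffer, which erases the C4 centre and should leave C2, the trisubstituted alkenes and the MOM ethers untouched.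

Step 12
Reactants: 16 (2S)-2-[5-geranyl-4-methoxy-2-(methoxymethoxy)phenyl]-5,7-bis(methoxymethoxy)-2,3-dihydro-4H-chromen-4-one
Product: 17 Kuwanon U, (2S)-2-(5-geranyl-2-hydroxy-4-methoxyphenyl)-5,7-dihydroxy-2,3-dihydro-4H-chromen-4-one
Conditions: 2 M aq. HCl (cat.)/MeOH, 40 °C, stopped at full conversion; ee checked by chiral HPLC
Reagents that add atoms: none
Why: Acid-catalysed transacetalisation of the three aryl MOM ethers to dimethoxymethane, mild enough that the geranyl chain (no ortho phenol, since its neighbours are OMe and H) and the C2 centre should survive, the 5-OH/C4=O hydrogen bond disfavouring ring opening to the chalcone.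

**Compound list**

1 | 5-bromoresorcinol | Oc1cc(O)cc(Br)c1 | starting material
2 | 1-(2-bromo-4,6-dihydroxyphenyl)ethan-1-one | CC(=O)c1c(O)cc(O)cc1Br | intermediate
3 | 1-[2-bromo-4,6-bis(methoxymethoxy)phenyl]ethan-1-one | CC(=O)c1c(OCOC)cc(OCOC)cc1Br | intermediate
4 | {1-[2-bromo-4,6-bis(methoxymethoxy)phenyl]ethenyl}oxy(trimethyl)silane | C=C(O[Si](C)(C)C)c1c(OCOC)cc(OCOC)cc1Br | intermediate
5 | 2-hydroxy-4-methoxybenzaldehyde | COc1ccc(C=O)c(O)c1 | starting material
6 | 5-bromo-2-hydroxy-4-methoxybenzaldehyde | COc1cc(O)c(C=O)cc1Br | intermediate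
7 | 5-bromo-4-methoxy-2-(methoxymethoxy)benzaldehyde | COCOc1cc(OC)c(Br)cc1C=O | intermediate
8 | 4-methoxy-2-(methoxymethoxy)-5-(4,4,5,5-tetramethyl-1,3,2-dioxaborolan-2-yl)benzaldehyde | COCOc1cc(OC)c(B2OC(C)(C)C(C)(C)O2)cc1C=O | intermediate
9 | geranyl bromide, (2E)-1-bromo-3,7-dimethylocta-2,6-diene | BrC/C=C(\C)CCC=C(C)C | starting material
10 | 5-geranyl-4-methoxy-2-(methoxymethoxy)benzaldehyde | COCOc1cc(OC)c(C/C=C(\C)CCC=C(C)C)cc1C=O | intermediate
11 | trichlorosilyl ether of aldol 12, (S) at the carbinol carbon (not isolated) | COc1cc(OCOC)c([C@@H](O[Si](Cl)(Cl)Cl)CC(=O)c2c(Br)cc(OCOC)cc2OCOC)cc1C/C=C(\C)CCC=C(C)C | intermediate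
12 | (3S)-1-[2-bromo-4,6-bis(methoxymethoxy)phenyl]-3-[5-geranyl-4-methoxy-2-(methoxymethoxy)phenyl]-3-hydroxypropan-1-one | COc1cc(OCOC)c([C@@H](O)CC(=O)c2c(Br)cc(OCOC)cc2OCOC)cc1C/C=C(\C)CCC=C(C)C | intermediate
13 | tetramethylammonium cyclic diacetoxyborate of diol 14, (4S,6S)-1,3,2-dioxaborinane (not isolated) | COc1cc(OCOC)c([C@@H]2C[C@@H](c3c(Br)cc(OCOC)cc3OCOC)O[B-](OC(C)=O)(OC(C)=O)O2)cc1C/C=C(\C)CCC=C(C)C.C[N+](C)(C)C | intermediate
14 | (1S,3S)-1-[2-bromo-4,6-bis(methoxymethoxy)phenyl]-3-[5-geranyl-4-methoxy-2-(methoxymethoxy)phenyl]propane-1,3-diol (anti) | COc1cc(OCOC)c([C@@H](O)C[C@H](O)c2c(Br)cc(OCOC)cc2OCOC)cc1C/C=C(\C)CCC=C(C)C | intermediate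
15 | (2S,4S)-2-[5-geranyl-4-methoxy-2-(methoxymethoxy)phenyl]-5,7-bis(methoxymethoxy)-3,4-dihydro-2H-chromen-4-ol (2,4-cis) | COc1cc(OCOC)c([C@@H]2C[C@H](O)c3c(OCOC)cc(OCOC)cc3O2)cc1C/C=C(\C)CCC=C(C)C | intermediate
16 | (2S)-2-[5-geranyl-4-methoxy-2-(methoxymethoxy)phenyl]-5,7-bis(methoxymethoxy)-2,3-dihydro-4H-chromen-4-one | COc1cc(OCOC)c([C@@H]2CC(=O)c3c(OCOC)cc(OCOC)cc3O2)cc1C/C=C(\C)CCC=C(C)C | intermediate
17 | Kuwanon U, (2S)-2-(5-geranyl-2-hydroxy-4-methoxyphenyl)-5,7-dihydroxy-2,3-dihydro-4H-chromen-4-one | COc1cc(O)c([C@@H]2CC(=O)c3c(O)cc(O)cc3O2)cc1C/C=C(\C)CCC=C(C)C | target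

**Step count and risks**

Total step count: 12 (A-ring branch steps 1–3, B-ring branch steps 4–7, common steps 8–12).
Longest linear sequence: 9 steps (steps 4–12, from 5 to 17).

Steps most likely to fail:

1. Step 10. β-Hydride elimination from the palladium alkoxide, with hydrodebromination of the arene, or sequestration of palladium by the diol may outrun C–O reductive elimination. Fallback: setting out from diol 14, the same O1–C8a bond would be made in a different catalytic manifold, a copper(I)-catalysed Ullmann-type intramolecular etherification (CuI, 3,4,7,8-tetramethyl-1,10-phenanthroline, Cs2CO3, toluene, 110 °C). Its copper alkoxide has no facile β-hydride pathway, and the C2–O bond is again left intact. This returns to the route at flavan-4-ol 15 and makes no new compound (F0).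

2. Step 8. Facial selectivity may be insufficient or addition to the electron-rich, ortho-substituted aldehyde slow, and the chlorosilane Lewis acid may strip MOM groups or ionise the silylated benzylic aldolate. Fallback: the stereocentre would be set by a ketone reduction of predictable sense instead of by C–C bond formation. Setting out from ketone 3 and aldehyde 10, the lithium enolate of 3 (LiHMDS, THF, −78 °C; AcOH quench) would add to 10 to give the racemic aldol rac-1-[2-bromo-4,6-bis(methoxymethoxy)phenyl]-3-[5-geranyl-4-methoxy-2-(methoxymethoxy)phenyl]-3-hydroxypropan-1-one F1. Dess–Martin oxidation (NaHCO3, CH2Cl2) would give the 1,3-diketone 1-[2-bromo-4,6-bis(methoxymethoxy)phenyl]-3-[5-geranyl-4-methoxy-2-(methoxymethoxy)phenyl]propane-1,3-dione F2. Noyori asymmetric transfer hydrogenation (RuCl(p-cymene)[(S,S)-TsDPEN], HCO2H/Et3N, rt) should then reduce only the unhindered carbonyl next to ring B, the (S,S)-catalyst giving the (S)-benzylic alcohol as with simple aryl ketones. The sequence returns to the route at aldol 12.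

3. Step 9. Acid-promoted ionisation of the electron-rich benzylic carbinol (elimination towards the chalcone, erosion of configuration) or sluggish hydride delivery to the doubly ortho-substituted ketone may occur. Fallback: setting out from aldol 12, a samarium-catalysed Evans–Tishchenko reduction (isobutyraldehyde, SmI2 cat., THF, −10 °C) would transfer hydride intramolecularly from the hemiacetal under non-acidic conditions. It should give the anti monoester (1S,3S)-3-[2-bromo-4,6-bis(methoxymethoxy)phenyl]-1-[5-geranyl-4-methoxy-2-(methoxymethoxy)phenyl]-3-hydroxypropyl 2-methylpropanoate F3. Methanolysis (K2CO3 cat., MeOH) would remove the ester and return to the route at diol 14.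

**Further compounds**

F0 | step 10 | none | none
F1 | step 8 | rac-1-[2-bromo-4,6-bis(methoxymethoxy)phenyl]-3-[5-geranyl-4-methoxy-2-(methoxymethoxy)phenyl]-3-hydroxypropan-1-one | COc1cc(OCOC)c(C(O)CC(=O)c2c(Br)cc(OCOC)cc2OCOC)cc1C/C=C(\C)CCC=C(C)C
F2 | step 8 | 1-[2-bromo-4,6-bis(methoxymethoxy)phenyl]-3-[5-geranyl-4-methoxy-2-(methoxymethoxy)phenyl]propane-1,3-dione | COc1cc(OCOC)c(C(=O)CC(=O)c2c(Br)cc(OCOC)cc2OCOC)cc1C/C=C(\C)CCC=C(C)C
F3 | step 9 | (1S,3S)-3-[2-bromo-4,6-bis(methoxymethoxy)phenyl]-1-[5-geranyl-4-methoxy-2-(methoxymethoxy)phenyl]-3-hydroxypropyl 2-methylpropanoate | COc1cc(OCOC)c([C@@H](OC(=O)C(C)C)C[C@H](O)c2c(Br)cc(OCOC)cc2OCOC)cc1C/C=C(\C)CCC=C(C)C
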